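**Retrosynthetic overview**
1. Target 13 ⇐ spiro-isoxazoline enone 11 by reductive N–O cleavage and imine hydrolysis. The isoxazoline carries the tertiary carbinol and the side-chain ketone in masked form until the last step, so the ring cannot dehydrate to a phenol on the way.
2. 11 ⇐ saturated spiro ketone 9 by α,β-dehydrogenation (only C8–C9 can be desaturated, because C5 is fully substituted).
3. 9 ⇐ achiral enone oxime 8 by the key step: enantioselective intramolecular addition of the oxime oxygen to C3 of the enone. This forms the tertiary C–O bond, the only stereocentre and the isoxazoline ring.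
4. 8 ⇐ oxime 4 + 3-ethoxycyclohex-2-enone 5 (oxime dianion addition, Stork–Danheiser transposition); 4 ⇐ linoleic acid 1 (MeLi, then NH2OH).
5. Ring order: the carbocycle is bought with 5; the isoxazoline ring is closed in step 4 and opened again in step 6.

Assumption: the facial sense of the new step 4 cannot be predicted with certainty; the route is written for whichever of the two pseudo-enantiomeric cinchona amines proves to give (5S)-9. A one-pot operation is counted as one step.

**Route**

Step 1
Reactants: 1 linoleic acid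
Product: 3 (10Z,13Z)-nonadeca-10,13-dien-2-one, via gem-diolate 2 (not isolated)
Conditions: MeLi (2.2 equiv), Et2O, 0 °C to rt; then poured into 1 M HCl, 0 °C
Reagents that add atoms: methyllithium, [Li]C
Why: Ketone synthesis from a carboxylic acid and an organolithium: the lithium carboxylate takes up one MeLi to give a gem-diolate that cannot over-add and collapses to the methyl ketone only on acidic quench, and the skipped Z,Z-diene is inert to MeLi at 0 °C.

Step 2
Reactants: 3 (10Z,13Z)-nonadeca-10,13-dien-2-one
Product: 4 (2E,10Z,13Z)-nonadeca-10,13-dien-2-one oxime (E major, about 3:1 over Z)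
Conditions: NH2OH·HCl, NaOAc, EtOH/H2O, rt
Reagents that add atoms: hydroxylamine hydrochloride, NO.Cl
Why: Oxime condensation under buffered conditions, in which the thermodynamic mixture favours the E isomer (OH syn to the methyl group), the geometry needed for step 3.

Step 3
Reactants: 4 (2E,10Z,13Z)-nonadeca-10,13-dien-2-one oxime, 5 3-ethoxycyclohex-2-en-1-one
Product: 8 3-[(2Z,10Z,13Z)-2-(hydroxyimino)nonadeca-10,13-dien-1-yl]cyclohex-2-en-1-one, via dilithio oxime 6 (not isolated), via carbinol adduct 7 (not isolated)
Conditions: LDA (2.3 equiv), THF, 0 °C; then 5 (1.3 equiv), −78 to 0 °C; then 1 M HCl, 0 °C, 20 min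
Reagents that add atoms: water, O
Why: Syn-directed α-lithiation of the oximate at the methyl group (LDA spares the bis-allylic CH2), 1,2-addition to the vinylogous ester and acid-induced Stork–Danheiser transposition give the 3-substituted enone with the oxime OH syn to the ring-bearing arm, while the minor Z-oxime gives a separable regioisomer.

Step 4
Reactants: 8 3-[(2Z,10Z,13Z)-2-(hydroxyimino)nonadeca-10,13-dien-1-yl]cyclohex-2-en-1-one
Product: 9 (5S)-3-[(8Z,11Z)-heptadeca-8,11-dien-1-yl]-1-oxa-2-azaspiro[4.5]dec-2-en-7-one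
Conditions: 9-amino-9-deoxy-epi-quinidine or 9-amino-9-deoxy-epi-quinine (10 mol %; the pseudo-enantiomer that gives the 5S ketone), CF3CO2H (20 mol %), PhMe, 0 °C, stopped at full conversion
Reagents that add atoms: none
Why: Proposed new method: iminium-catalysed enantioselective 5-exo-trig oxa-Michael spirocyclisation of a tethered ketoxime onto a β,β-disubstituted cyclic enone, in which the cinchona primary amine condenses with the ring ketone to an iminium ion, its protonated quinuclidine hydrogen-bonds the oxime OH and delivers the oxygen to one face of C3, and enamine protonation and hydrolysis release the spiro-isoxazoline with the tertiary C–O stereocentre (5S) set under catalyst control; the closest known reaction types are the primary-amine-salt-catalysed asymmetric epoxidation and hydroperoxidation of 3-substituted cyclohexenones and the intermolecular amine-catalysed oxa-Michael addition of oximes to enones, neither shown intramolecularly to build a spiro-isoxazoline with a tetrasubstituted C–O centre.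

Step 5
Reactants: 9 (5S)-3-[(8Z,11Z)-heptadeca-8,11-dien-1-yl]-1-oxa-2-azaspiro[4.5]dec-2-en-7-one
Product: 11 (5S)-3-[(8Z,11Z)-heptadeca-8,11-dien-1-yl]-1-oxa-2-azaspiro[4.5]deca-2,8-dien-7-one, via lithium enolate 10 (not isolated)
Conditions: LDA (1.05 equiv), THF, −78 °C; then PhS(Cl)=N-t-Bu (1.2 equiv), −78 °C; pH 7 buffer
Reagents that add atoms: none
Why: Mukaiyama dehydrogenation: kinetic deprotonation takes place at the unhindered C8 away from the quaternary oxygen-bearing C5, the enolate is sulfenylated at sulfur and the sulfilimine undergoes syn-elimination at −78 °C, which leaves the isoxazoline, the skipped diene and the stereocentre untouched.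

Step 6
Reactants: 11 (5S)-3-[(8Z,11Z)-heptadeca-8,11-dien-1-yl]-1-oxa-2-azaspiro[4.5]deca-2,8-dien-7-one
Product: 13 (5S)-5-hydroxy-5-[(10Z,13Z)-2-oxononadeca-10,13-dien-1-yl]cyclohex-2-en-1-one, via hydroxy imine 12 (not isolated)
Conditions: Mo(CO)6 (1 equiv), MeCN/H2O 10:1, 70 °C
Reagents that add atoms: water, O
Why: Mo(CO)6-mediated reductive N–O cleavage of the 2-isoxazoline and hydrolysis of the resulting β-hydroxy imine in the flask unmask the β-hydroxy ketone near neutral pH without breaking a bond at the stereocentre and without touching the enone or the isolated Z-alkenes.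

**Compound list**
1 | linoleic acid, (9Z,12Z)-octadeca-9,12-dienoic acid | CCCCC/C=C\C/C=C\CCCCCCCC(=O)O | starting material
2 | gem-diolate, dilithium (10Z,13Z)-nonadeca-10,13-diene-2,2-diolate | CCCCC/C=C\C/C=C\CCCCCCCC(C)(O[Li])O[Li] | intermediate (not isolated)
3 | (10Z,13Z)-nonadeca-10,13-dien-2-one | CCCCC/C=C\C/C=C\CCCCCCCC(C)=O | intermediate
4 | (2E,10Z,13Z)-nonadeca-10,13-dien-2-one oxime (OH syn to CH3) | CCCCC/C=C\C/C=C\CCCCCCC/C(C)=N/O | intermediate
5 | 3-ethoxycyclohex-2-en-1-one | CCOC1=CC(=O)CCC1 | starting material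
6 | dilithio oxime, C1,O-dilithiated 4 | CCCCC/C=C\C/C=C\CCCCCCC/C(C[Li])=N/O[Li] | intermediate (not isolated)
7 | carbinol adduct, 3-ethoxy-1-[(2Z,10Z,13Z)-2-(hydroxyimino)nonadeca-10,13-dien-1-yl]cyclohex-2-en-1-ol (racemic) | CCCCC/C=C\C/C=C\CCCCCCC/C(CC1(O)C=C(OCC)CCC1)=N/O | intermediate (not isolated)
8 | 3-[(2Z,10Z,13Z)-2-(hydroxyimino)nonadeca-10,13-dien-1-yl]cyclohex-2-en-1-one | CCCCC/C=C\C/C=C\CCCCCCC/C(CC1=CC(=O)CCC1)=N/O | intermediate
9 | (5S)-3-[(8Z,11Z)-heptadeca-8,11-dien-1-yl]-1-oxa-2-azaspiro[4.5]dec-2-en-7-one | CCCCC/C=C\C/C=C\CCCCCCCC1=NO[C@]2(C1)CCCC(=O)C2 | intermediate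
10 | lithium enolate, lithium (5S)-3-[(8Z,11Z)-heptadeca-8,11-dien-1-yl]-1-oxa-2-azaspiro[4.5]deca-2,7-dien-7-olate | CCCCC/C=C\C/C=C\CCCCCCCC1=NO[C@]2(C1)CCC=C(O[Li])C2 | intermediate (not isolated)
11 | (5S)-3-[(8Z,11Z)-heptadeca-8,11-dien-1-yl]-1-oxa-2-azaspiro[4.5]deca-2,8-dien-7-one | CCCCC/C=C\C/C=C\CCCCCCCC1=NO[C@]2(C1)CC=CC(=O)C2 | intermediate
12 | hydroxy imine, (5S)-5-hydroxy-5-[(10Z,13Z)-2-iminononadeca-10,13-dien-1-yl]cyclohex-2-en-1-one | CCCCC/C=C\C/C=C\CCCCCCCC(=N)C[C@@]1(O)CC=CC(=O)C1 | intermediate (not isolated)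
13 | (5S)-5-hydroxy-5-[(10Z,13Z)-2-oxononadeca-10,13-dien-1-yl]cyclohex-2-en-1-one | CCCCC/C=C\C/C=C\CCCCCCCC(=O)C[C@@]1(O)CC=CC(=O)C1 | target

**Step count and risks**
Total steps: 6. Longest linear sequence: 6 (from linoleic acid 1).

The three steps most likely to fail:

Step 4 (the proposed new step). Three things can go wrong. Oxime 8 may close without the catalyst, already during the acidic work-up of step 3 or by simple acid catalysis, and give racemic material. The closure is reversible through the product enamine, so the ee may erode with time. The amine may rest as the exocyclic dienamine. The fallback uses known chemistry and sets out from 8: ring closure with an achiral base (DBU, 10 mol %, CH2Cl2, 0 °C) gives the racemic spiro ketone F1. Preparative chiral SFC on an amylose carbamate phase then separates (5S)-9 from the (5R)-enantiomer F2. The fallback comes back to the route at 9.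

Step 5. If some deprotonation occurs at C6, the enolate expels the oximate oxygen from C5 (E1cB). That opens the isoxazoline, racemises the centre and leads on to a phenol. Enone 11 itself is base-sensitive. The fallback sets out from 9: LDA is added to 9 premixed with Me3SiCl in THF at −78 °C (internal quench), so the enolate is trapped as it forms. This gives the silyl enol ether F3, which is freed from any regioisomer by chromatography. Pd(OAc)2 in MeCN at rt (Saegusa–Ito oxidation) then gives the enone under neutral conditions. The fallback comes back at 11.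

Step 6. Mo(0) species may isomerise the skipped diene or reduce the enone, and hot aqueous medium may dehydrate the product to the 3-substituted phenol. The fallback sets out from 11 and removes the enone before the N–O bond is cleaved. Luche reduction (NaBH4, CeCl3·7H2O, MeOH, −40 °C) gives the allylic alcohol F4 as a mixture of carbinol epimers. SmI2 with B(OH)3 in THF/H2O at 0 °C cleaves the N–O bond to the imino diol F5, which hydrolyses in the flask to the keto diol F6. MnO2 in CH2Cl2 at rt oxidises only the secondary allylic alcohol and gives the enone. The fallback comes back at the target 13.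

**Further compounds**
F1 | step 4 | racemic 3-[(8Z,11Z)-heptadeca-8,11-dien-1-yl]-1-oxa-2-azaspiro[4.5]dec-2-en-7-one | CCCCC/C=C\C/C=C\CCCCCCCC1=NOC2(C1)CCCC(=O)C2
F2 | step 4 | (5R)-3-[(8Z,11Z)-heptadeca-8,11-dien-1-yl]-1-oxa-2-azaspiro[4.5]dec-2-en-7-one | CCCCC/C=C\C/C=C\CCCCCCCC1=NO[C@@]2(C1)CCCC(=O)C2
F3 | step 5 | (5S)-3-[(8Z,11Z)-heptadeca-8,11-dien-1-yl]-7-(trimethylsilyloxy)-1-oxa-2-azaspiro[4.5]deca-2,7-diene | CCCCC/C=C\C/C=C\CCCCCCCC1=NO[C@]2(C1)CCC=C(O[Si](C)(C)C)C2
F4 | step 6 | (5S)-3-[(8Z,11Z)-heptadeca-8,11-dien-1-yl]-1-oxa-2-azaspiro[4.5]deca-2,8-dien-7-ol (C7 epimers) | CCCCC/C=C\C/C=C\CCCCCCCC1=NO[C@]2(C1)CC=CC(O)C2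
F5 | step 6 | (1S)-1-[(10Z,13Z)-2-iminononadeca-10,13-dien-1-yl]cyclohex-4-ene-1,3-diol (C3 epimers, not isolated) | CCCCC/C=C\C/C=C\CCCCCCCC(=N)C[C@@]1(O)CC=CC(O)C1
F6 | step 6 | (10Z,13Z)-1-[(1R)-1,5-dihydroxycyclohex-3-en-1-yl]nonadeca-10,13-dien-2-one (C5 epimers; same geometry at the tertiary carbinol as 13, descriptor changes by priority only) | CCCCC/C=C\C/C=C\CCCCCCCC(=O)C[C@@]1(O)CC=CC(O)C1
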